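**Retrosynthetic overview** (target numbering is used for all spiro compounds: ring A = C1–C6, with C1 the methylidene-bearing carbon, C2 the ketone, C4 the C–Br carbon, C5 the CMe2 carbon, C6 the spiro atom; ring B = C6–C11, with C8 = CHBr and C9 = C(Cl)Me)
1. The C1 methylidene comes from a final Mannich methylenation, the trans C8–Br/C9–Cl pair from BrCl addition to a C8=C9 alkene, and the C4–Br bond from a 2,4-dione through its C2 vinylogous amide (1,3-transposition of O into Br).
2. Ring A is closed at C3–C4 by an intramolecular Claisen (Dieckmann-type) cyclisation. The enabling feature is that the ester carbon C4 sits on the quaternary C5 (no α-hydrogen, no self-condensation) and is 1,5 to the C2 methyl ketone on the other branch of C6, so the kinetic C3 enolate can only close the six-membered ring A. One operation then completes the spiro[5.5] skeleton and delivers C2 and C4 at the oxidation levels needed for the ketone and the bromoalkene.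
3. C6 and ring B come from a catalytic enantioselective Diels–Alder reaction of isoprene with a 2-(tert-alkyl)acrolein; the formyl group is then homologated to the acetonyl branch.
4. Order of ring formation: ring B (step 3), then ring A (step 5); all later steps are functional-group changes.

Key step: step 5

Assumption: the facial sense of the chiral oxazaborolidinium catalyst in step 3 is taken by analogy with 2-bromoacrolein plus isoprene, so that the (R)-catalyst gives (1R)-5; if the sense is opposite, the (S)-catalyst is used.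

**Step 1**
Reactants: 1 methyl 2,2-dimethylpent-4-enoate
Product: 2 methyl 2,2-dimethyl-4-oxobutanoate
Conditions: OsO4 (cat.), NaIO4, 2,6-lutidine, dioxane/H2O, rt
Reagents that add atoms: sodium periodate, [Na+].[O-]I(=O)(=O)=O (oxygen, relayed through OsO4)
Why: Lemieux–Johnson oxidative cleavage of the only (terminal) alkene; the hindered, non-enolisable ester is untouched.

**Step 2**
Reactants: 2 methyl 2,2-dimethyl-4-oxobutanoate
Product: 3 methyl 3-formyl-2,2-dimethylbut-3-enoate
Conditions: 37% aq. HCHO, pyrrolidine (10 mol%), propionic acid (10 mol%), i-PrOH, 45 °C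
Reagents that add atoms: formaldehyde, C=O
Why: Organocatalytic Mannich condensation–elimination (α-methylenation of an aldehyde) through the pyrrolidine enamine of 2; only C3 carries α-hydrogens.

**Step 3**
Reactants: 3 methyl 3-formyl-2,2-dimethylbut-3-enoate; 4 isoprene
Product: 5 methyl 2-[(1R)-1-formyl-4-methylcyclohex-3-en-1-yl]-2-methylpropanoate
Conditions: (R)-3,3-diphenyl-1-(2-methylphenyl)tetrahydro-1H,3H-pyrrolo[1,2-c][1,3,2]oxazaborole (20 mol%), (CF3SO2)2NH (18 mol%), CH2Cl2, −78 → −40 °C
Reagents that add atoms: none
Why: Lewis-acid-catalysed Diels–Alder reaction of a 2-substituted acrolein, in which the chiral oxazaborolidinium ion binds the s-trans enal and shields one face of the C=C bond so that isoprene adds to the other and sets the quaternary C1 (later spiro C6) as R, while the "para" orientation puts the ring methyl 1,4 to it; a methylene flanked by a carbonyl and a CMe2 carbon reacting with isoprene is the classical entry to chamigrene spiro centres.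

**Step 4**
Reactants: 5 methyl 2-[(1R)-1-formyl-4-methylcyclohex-3-en-1-yl]-2-methylpropanoate
Product: 7 methyl 2-methyl-2-[(1S)-4-methyl-1-(2-oxopropyl)cyclohex-3-en-1-yl]propanoate, via enol ether 6 (not isolated)
Conditions: Ph3P+CH(OMe)CH3 Cl−, t-BuOK, THF, 0 °C → rt; then 1 M HCl, THF, rt
Reagents that add atoms: (1-methoxyethyl)triphenylphosphonium chloride, COC(C)[P+](c1ccccc1)(c1ccccc1)c1ccccc1.[Cl-]; water, O
Why: Wittig olefination with an α-methoxyalkylidene ylide and hydrolysis of the enol ether converts the aldehyde into the homologous methyl ketone; the quaternary stereocentre cannot epimerise (its descriptor changes only through CIP priorities).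

**Step 5**
Reactants: 7 methyl 2-methyl-2-[(1S)-4-methyl-1-(2-oxopropyl)cyclohex-3-en-1-yl]propanoate
Product: 8 (6S)-5,5,9-trimethylspiro[5.5]undec-8-ene-2,4-dione
Conditions: LiN(SiMe3)2 (2.2 equiv), THF, −78 → 0 °C; then 1 M HCl
Reagents that add atoms: none
Why: The amide base removes a methyl proton of the ketone under kinetic control; the C3 enolate adds to the C4 ester carbonyl, methoxide leaves, and the 1,3-dione is deprotonated by the second equivalent of base, which makes the closure irreversible. The closest known reaction type is the Dieckmann-type (intramolecular Claisen) cyclisation of 5-oxo esters to cyclohexane-1,3-diones. Ring A closes in the 6-(enolendo)-exo-trig mode. No new stereocentre is formed, and C6 has no acidic hydrogen. The step needs regioselection between the two ketone enolates and suppression of retro-Michael loss of the CMe2CO2Me branch from the C1 enolate; both are secured by kinetic deprotonation at the unhindered methyl group at −78 °C, and the C1 enolate could in any case only close a four-membered ring. Self-condensation of the ester is excluded because C4 sits on the quaternary C5.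

**Step 6**
Reactants: 8 (6S)-5,5,9-trimethylspiro[5.5]undec-8-ene-2,4-dione
Product: 9 (6S)-5,5,9-trimethyl-2-(pyrrolidin-1-yl)spiro[5.5]undeca-2,8-dien-4-one
Conditions: pyrrolidine, TsOH·H2O (cat.), toluene, reflux, Dean–Stark
Reagents that add atoms: pyrrolidine, C1CCNC1
Why: Condensation of a cyclic 1,3-dione with a secondary amine to a vinylogous amide, the amine adding to the less hindered C2 carbonyl (flanked by C1H2) and not to C4 next to the quaternary C5, which decides where oxygen and bromine end up.

**Step 7**
Reactants: 9 (6S)-5,5,9-trimethyl-2-(pyrrolidin-1-yl)spiro[5.5]undeca-2,8-dien-4-one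
Product: 11 (6S)-4-bromo-5,5,9-trimethylspiro[5.5]undeca-3,8-dien-2-one, via bromoiminium salt 10 (not isolated)
Conditions: (COBr)2, CH2Cl2, 0 °C; then sat. aq. NaHCO3, THF, rt
Reagents that add atoms: oxalyl bromide, O=C(Br)C(=O)Br; water, O
Why: Vinylogous Vilsmeier-type activation, in which oxalyl bromide acylates the C4 oxygen of the vinylogous amide, bromide replaces it by addition–elimination (loss of CO and CO2), and hydrolysis of the 3-bromoalkenyl iminium ion at the less hindered C2 unveils the ketone, as in the aqueous work-up of β-halovinyl iminium salts.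

**Step 8**
Reactants: 11 (6S)-4-bromo-5,5,9-trimethylspiro[5.5]undeca-3,8-dien-2-one
Product: 12 (6R,8S,9S)-4,8-dibromo-9-chloro-5,5,9-trimethylspiro[5.5]undec-3-en-2-one
Conditions: NBS and HCl (4 M in dioxane) premixed in CH2Cl2 at −78 °C; then 11, −78 °C
Reagents that add atoms: N-bromosuccinimide, O=C1CCC(=O)N1Br; hydrogen chloride, Cl
Why: Electrophilic anti addition of BrCl to the only electron-rich alkene (the bromoenone C=C is deactivated), where the bromonium ion should form on the ring-B face anti to the pseudo-axial C1H2 branch (the face of the equatorial C5) and chloride should open it at the tertiary C9 from the C1 side, placing Br on C8 cis to C5 and Cl on C9 trans to it (C6 changes descriptor through CIP priorities only).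

**Step 9**
Reactants: 12 (6R,8S,9S)-4,8-dibromo-9-chloro-5,5,9-trimethylspiro[5.5]undec-3-en-2-one
Product: 15 (6S,8S,9S)-4,8-dibromo-9-chloro-5,5,9-trimethyl-1-methylidenespiro[5.5]undec-3-en-2-one, via Mannich base 13 (not isolated), via methiodide 14 (not isolated)
Conditions: LiN(SiMe3)2, THF, −78 °C; CH2=NMe2+ I−, −78 → 0 °C; then MeI, rt; then sat. aq. NaHCO3, CH2Cl2
Reagents that add atoms: dimethyl(methylidene)ammonium iodide, C=[N+](C)C.[I-]
Why: Mannich reaction of the kinetic lithium dienolate (C1 is the only enolisable position) with the preformed iminium salt, N-methylation and E1cB loss of trimethylamine give the α-methylene ketone; the equatorial C8–Br and C9–Cl bonds have no antiperiplanar hydrogen and no stereocentre is epimerisable.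

**Compound list**
1 | methyl 2,2-dimethylpent-4-enoate | C=CCC(C)(C)C(=O)OC | starting material
2 | methyl 2,2-dimethyl-4-oxobutanoate | O=CCC(C)(C)C(=O)OC | intermediate
3 | methyl 3-formyl-2,2-dimethylbut-3-enoate | C=C(C=O)C(C)(C)C(=O)OC | intermediate
4 | isoprene (2-methylbuta-1,3-diene) | C=CC(C)=C | starting material
5 | methyl 2-[(1R)-1-formyl-4-methylcyclohex-3-en-1-yl]-2-methylpropanoate | COC(=O)C(C)(C)[C@@]1(C=O)CCC(C)=CC1 | intermediate
6 | methyl 2-[(1S)-1-(2-methoxyprop-1-en-1-yl)-4-methylcyclohex-3-en-1-yl]-2-methylpropanoate (E/Z mixture) | COC(=O)C(C)(C)[C@@]1(C=C(C)OC)CCC(C)=CC1 | intermediate (not isolated)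
7 | methyl 2-methyl-2-[(1S)-4-methyl-1-(2-oxopropyl)cyclohex-3-en-1-yl]propanoate | COC(=O)C(C)(C)[C@@]1(CC(C)=O)CCC(C)=CC1 | intermediate
8 | (6S)-5,5,9-trimethylspiro[5.5]undec-8-ene-2,4-dione | C1C(=O)CC(=O)C(C)(C)[C@]12CCC(C)=CC2 | intermediate
9 | (6S)-5,5,9-trimethyl-2-(pyrrolidin-1-yl)spiro[5.5]undeca-2,8-dien-4-one | C1C(N3CCCC3)=CC(=O)C(C)(C)[C@]12CCC(C)=CC2 | intermediate
10 | 1-[(6S)-4-bromo-5,5,9-trimethylspiro[5.5]undeca-3,8-dien-2-ylidene]pyrrolidin-1-ium bromide | C1C(=[N+]3CCCC3)C=C(Br)C(C)(C)[C@]12CCC(C)=CC2.[Br-] | intermediate (not isolated)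
11 | (6S)-4-bromo-5,5,9-trimethylspiro[5.5]undeca-3,8-dien-2-one | C1C(=O)C=C(Br)C(C)(C)[C@]12CCC(C)=CC2 | intermediate
12 | (6R,8S,9S)-4,8-dibromo-9-chloro-5,5,9-trimethylspiro[5.5]undec-3-en-2-one | C1C(=O)C=C(Br)C(C)(C)[C@]12CC[C@](C)(Cl)[C@@H](Br)C2 | intermediate
13 | (6S,8S,9S)-4,8-dibromo-9-chloro-1-[(dimethylamino)methyl]-5,5,9-trimethylspiro[5.5]undec-3-en-2-one (C1 epimers) | CN(C)CC1C(=O)C=C(Br)C(C)(C)[C@]12CC[C@](C)(Cl)[C@@H](Br)C2 | intermediate (not isolated)
14 | {[(6S,8S,9S)-4,8-dibromo-9-chloro-5,5,9-trimethyl-2-oxospiro[5.5]undec-3-en-1-yl]methyl}trimethylammonium iodide (C1 epimers) | C[N+](C)(C)CC1C(=O)C=C(Br)C(C)(C)[C@]12CC[C@](C)(Cl)[C@@H](Br)C2.[I-] | intermediate (not isolated)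
15 | (6S,8S,9S)-4,8-dibromo-9-chloro-5,5,9-trimethyl-1-methylidenespiro[5.5]undec-3-en-2-one | C=C1C(=O)C=C(Br)C(C)(C)[C@]12CC[C@](C)(Cl)[C@@H](Br)C2 | target

**Step count and risks**
Total step count: 9. Longest linear sequence: 9 steps (1 → 15; isoprene 4 enters in step 3).

Steps most likely to fail:

1. Step 8. The bromonium ion may form on the other face of the ring-B alkene, which a chair-like trans-diaxial opening with the C1 branch axial would favour; this would give the C8/C9 diastereomer. Opening at the secondary carbon and halide scrambling are further losses. Fallback, from 11 back to 12: the two bonds are made in separate events. NBS in aqueous acetone at 0 °C should give the bromohydrin (6R,8S,9S)-4,8-dibromo-9-hydroxy-5,5,9-trimethylspiro[5.5]undec-3-en-2-one F1, in which water has opened the bromonium ion at C9 and which can be purified to one diastereomer. HCl (4 M in dioxane) in CH2Cl2 at 0 °C should then replace the tertiary hydroxyl by chloride with retention through the bromine-bridged cation, giving 12.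

2. Step 3. The hindered 2-(tert-alkyl)acrolein may react slowly or with poor facial discrimination, and isoprene may oligomerise at the strongly acidic catalyst. Fallback, from 3 and 4 back to 5: a racemic cycloaddition with EtAlCl2 (cat.) in CH2Cl2 at −78 °C gives racemic methyl 2-(1-formyl-4-methylcyclohex-3-en-1-yl)-2-methylpropanoate F2. Condensation with (1S,2S)-N,N'-dimethyl-1,2-diphenylethane-1,2-diamine (4 Å sieves, Et2O) gives diastereomeric aminals. The one from the (1R)-aldehyde, methyl 2-[(1R)-1-[(4S,5S)-1,3-dimethyl-4,5-diphenylimidazolidin-2-yl]-4-methylcyclohex-3-en-1-yl]-2-methylpropanoate F3, is separated by chromatography and hydrolysed with dilute aqueous HCl to 5.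

3. Step 4. The disubstituted ylide may fail to add to the neopentyl aldehyde flanked by two quaternary carbons. Fallback, from 5 back to 7: the chain is built one carbon at a time. The smaller ylide Ph3P=CHOMe (from (methoxymethyl)triphenylphosphonium chloride and t-BuOK, THF) gives methyl 2-[(1S)-1-(2-methoxyethenyl)-4-methylcyclohex-3-en-1-yl]-2-methylpropanoate F4. Aqueous HCl gives methyl 2-methyl-2-[(1S)-4-methyl-1-(2-oxoethyl)cyclohex-3-en-1-yl]propanoate F5. MeMgBr in THF at −78 °C (the neopentyl ester is spared) gives methyl 2-[(1S)-1-(2-hydroxypropyl)-4-methylcyclohex-3-en-1-yl]-2-methylpropanoate F6 (carbinol epimers), and oxidation with DMP in CH2Cl2 gives 7.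

**Further compounds**
F1 | step 8 | (6R,8S,9S)-4,8-dibromo-9-hydroxy-5,5,9-trimethylspiro[5.5]undec-3-en-2-one | C1C(=O)C=C(Br)C(C)(C)[C@]12CC[C@](C)(O)[C@@H](Br)C2
F2 | step 3 | racemic methyl 2-(1-formyl-4-methylcyclohex-3-en-1-yl)-2-methylpropanoate | COC(=O)C(C)(C)C1(C=O)CCC(C)=CC1
F3 | step 3 | methyl 2-[(1R)-1-[(4S,5S)-1,3-dimethyl-4,5-diphenylimidazolidin-2-yl]-4-methylcyclohex-3-en-1-yl]-2-methylpropanoate | COC(=O)C(C)(C)[C@@]1(C2N(C)[C@@H](c3ccccc3)[C@H](c3ccccc3)N2C)CCC(C)=CC1
F4 | step 4 | methyl 2-[(1S)-1-(2-methoxyethenyl)-4-methylcyclohex-3-en-1-yl]-2-methylpropanoate (E/Z mixture) | COC(=O)C(C)(C)[C@@]1(C=COC)CCC(C)=CC1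
F5 | step 4 | methyl 2-methyl-2-[(1S)-4-methyl-1-(2-oxoethyl)cyclohex-3-en-1-yl]propanoate | COC(=O)C(C)(C)[C@@]1(CC=O)CCC(C)=CC1
F6 | step 4 | methyl 2-[(1S)-1-(2-hydroxypropyl)-4-methylcyclohex-3-en-1-yl]-2-methylpropanoate (carbinol epimers) | COC(=O)C(C)(C)[C@@]1(CC(C)O)CCC(C)=CC1
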